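Readings and results are calculated for an exercise, and the scatter is random.

Per minute, what share of the J still present turns into Z? Call that share k, the pseudo-first-order constant; with the active catalyst unchanged, k stays flat along a run when the order in J is one.

| flask | J | X | time |
|---|---|---|---|
| Wednesday's | 0.0500 M | 0.00400 M |  |
| Tuesday's | 0.0500 M | 0.00600 M |  |
| Sunday's | 0.0100 M | 0.00400 M | 12 min |

| run | time / min | [Z] / M |
|---|---|---|
| Wednesday's run | 0.68 | 0.0016 |
| Wednesday's run | 2.1 | 0.0042 |
| Wednesday's run | 4.0 | 0.0093 |
| Wednesday's run | 6.3 | 0.0136 |
| Wednesday's run | 9.0 | 0.0192 |
| Wednesday's run | 12 | 0.0236 |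
| Tuesday's run | 0.68 | 0.0015 |
| Tuesday's run | 2.1 | 0.0064 |
| Tuesday's run | 4.0 | 0.0118 |
| Tuesday's run | 6.3 | 0.0166 |
| Tuesday's run | 9.0 | 0.0225 |
| Tuesday's run | 12 | 0.0281 |

(scatter of a reading: 4 × 10⁻⁴ M)

- apparent order in [X] of the starting rate, round the charge of the Wednesday's run (the rate where two percent of its J have turned into Z)
- Z in the Sunday's run at 12 min, as a share of the J charged
- which of these the readings show (the catalyst dies in pairs / the substrate pairs with itself / the catalyst dies by itself)

- Overall: J -> Z, with X as catalyst.
- Constant volume, constant temperature.
- What is held in complexes is read along with the free species.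
- An order is taken over about fifteen percent of the charge, up and down.

Does k stay flat? In Wednesday's run it is 0.0504 /min up to 6.3 min and 0.0564 /min from there to 12 min, so k is higher later. In Tuesday's run, split at the same time, it goes from 0.0640 /min to 0.0740 /min. The scatter of the one reading at 6.3 min moves the ratio of Wednesday's two k values by about 6.92%, so one run is weak evidence, but both runs drift the same way.

What order does the drift mean? In Wednesday's run the mean J falls from 0.04320 M to 0.03140 M. I define n, the apparent order in J, as one plus the logarithm of the rise in k over the logarithm of the fall in mean J. This gives 0.649 for Wednesday's run and 0.647 for Tuesday's, and I carry their mean, 0.648.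

At order one in J a dying catalyst lowers k with time, but k rises in Wednesday's run and in Tuesday's run, so I choose the substrate pairing with itself. The early k values give an order in X of about 0.591.

What does n give for Sunday's run? Its X equals Wednesday's, so with J at a middle value of 0.007500 M, k becomes 0.0933 /min, and Z reaches 67.3% of the charge at 12 min.

The forecast, holding that “the rate looks first order in J”, gives an order in X of 0.68 (0.5 to 0.9), a share of 47% (40% to 56%) of the J charged in Sunday's run, and the choice that the catalyst dies in pairs, and so differs from me on the order in J, Sunday's share and the choice.

The flask gives an order in X of 0.52, a share of 58.6% of the J charged in Sunday's run at 12 min, and the answer that the substrate pairs with itself; Sunday's share lies 8.7 percentage points below my reckoning.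

    2 X ⇌ X2, settled at all times (23600 /M)
    X + J → Z + X (295.8 /M/min)
    2 J ⇌ J2, settled at all times (11.20 /M)

The constant of 2 J ⇌ J2 times the charged J is 0.560 in Wednesday's run and 0.112 in Sunday's run. Sunday's 58.6% means an average k of 0.0734 /min at a mean J of 0.007072 M. Held against Wednesday's later stretch, that puts n at 0.822, higher than the 0.648 I carried.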